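# Proposed total synthesis of CNP0263622.1 (compound 27)

## Analysis of the target

Compound 27 is a profisetinidin-type tetraflavanoid. It holds three 5-deoxy flavan-3-ol units of the fisetinidol type (A, B and D: benzo ring with one hydroxyl at C7, catechol ring at C2) and one (+)-catechin unit (C: hydroxyls at C5 and C7). The units are joined by three C(sp3)–C(sp2) bonds, C4(A)–C6(B), C4(B)–C6(C) and C4(D)–C8(C), so the benzo ring of the catechin unit is fully substituted and unit A ends a linear A–B–C arm.

There are eleven stereocentres. C2 and C3 of all four units are (2R,3S), with aryl and hydroxyl trans. C4 of units A, B and D each carries its aryl group trans to the C3 hydroxyl and cis to the C2 aryl group (all-trans).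

The sensitive groups are thirteen phenolic hydroxyls (four air-sensitive catechols), four secondary alcohols, the benzylic O1–C2 ether bonds and the benzylic C4–aryl bonds, which ionise under strong acid. This calls for benzyl ethers throughout and one hydrogenolysis at the end.

The main difficulty is that the benzo rings of units B and D are the same resorcinol-type nucleophile (C6 para to O1 and ortho to O7). Joining unit A to a B–C–D trimer by attack of an arene on a C4 cation therefore cannot tell the two C6 positions apart. In addition, C6 of the catechin ring lies between two oxygens, and a 5-deoxy C4 cation needs an extra control element for its facial selectivity.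

The strategy rests on unit A. Its C3 hydroxyl and C4 hydrogen lie on the same face of the pyran ring, opposite the C2 aryl group. This is the result of a syn addition of H and OH across a C3=C4 double bond from the face away from the C2 aryl group. The pyran ring of unit A can thus be taken back to a 4-aryl-2H-chromene, whose C3=C4 bond is closed by metathesis and whose C4–C6(B) bond becomes an aryl–alkenyl bond fixed in position by a halogen on unit B.

## Retrosynthetic reasoning

**27 from 26.** All sixteen O-benzyl bonds are cut last. Compound 26 carries the full skeleton and all eleven stereocentres, and hydrogenolysis leaves the C2–O1 and C4–aryl bonds alone.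

**26 from 24.** The C3–O and C4–H bonds of unit A are removed to give the flav-3-ene 24. Hydroboration–oxidation must add boron at C3 and hydrogen at C4 on the face away from the C2 aryl group. One stereocentre (C2) then sets the other two, and no acid-mediated step is needed on the tetramer.

**24 from 23.** The C3=C4 bond of unit A is cut to give diene 23: a 1,1-diarylethene on C6 of unit B and an O-bound 1-arylallyl group on the neighbouring resorcinol ring. The cut is placed here because both alkene termini are then simple methylene groups that leave as a two-carbon fragment. The forward ring closure makes no stereocentre and only has to close a six-membered ring.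

**23 from 22 and 4.** The O1–C2 bond of unit A is cut to give phenol 22 and the linear cinnamyl carbonate 4. An iridium-catalysed asymmetric allylic etherification must give the branched ether and set C2 of unit A by catalyst control, independently of the ten stereocentres already present.

**22 from 17 and 20, through 21.** The bond between C6 of unit B and the future C4 of unit A is cut as an sp2–sp2 bond. The partners are aryl bromide 17 and the tosylhydrazone 20 of a silyl-protected 2-hydroxyacetophenone. The bromine marks C6 of unit B and no other carbon, which removes the B-versus-D ambiguity. The silyl ether is the only protecting group orthogonal to the benzyl ethers, and desilylation of 21 frees the phenol 22.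

**17 from 14 and 11, through 15 and 16.** The C4(B)–C6(C) bond is cut to give dimer 14 as the nucleophile and the brominated diacetate 11 as the C4 electrophile. The only phloroglucinol-type position left in 14 is C6 of the catechin ring. The C3 acetate of 11 must steer the arene to the face trans to it, and the bromine blocks the nucleophilic C6 of 11 itself. Exchange of the acetates for benzyl ethers (15 to 16 to 17) makes the trimer stable to the base used later.

**14 from 10 and 13.** The C4(D)–C8(C) bond is cut in the same way. C8 is the inherently most reactive position of benzylated catechin 13, so the order "D first at C8, B second at C6" follows the natural reactivity.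

**11 and 10 from 8, through 9.** Both fisetinidol electrophiles come from one flav-3-ene, 8. Syn-dihydroxylation anti to the C2 aryl group gives diol 9 and sets C3, acetylation gives 10, and electrophilic bromination of 10 at C6 gives 11.

**8 from 6 and 4, through 7.** The small flavene is made by the same pair of reactions as unit A, on a simple model of the key step: asymmetric allylic etherification of vinylphenol 6 with 4 sets C2 in 7, and ring closure gives 8.

**Starting materials.** Carbonate 4 comes from caffeic acid 1 through 2 and 3. Vinylphenol 6 comes from aldehyde 5, 13 from (+)-catechin 12, and 20 from ketone 18 through 19. Ketone 18 already has the acetyl group in place on the resorcinol ring, so no regiochemical question arises on that ring.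

## Alternatives that were turned down

**Alternative 1:** The three catechol rings of units A, B and D are cut off at their C2–aryl bonds. This leaves the core A2, in which the three pyran rings are lactol acetates with a participating acetate at C3, and the arene A3. In the forward key step a boron Lewis acid would ionise the three C2 acetates, and A3 would attack each oxocarbenium ion para to a benzyloxy group, giving A1.

- For: A3 is a bulk arene. The trans control by the C3 acetate is the same principle used here at C4. Three bonds and three stereocentres would form in one flask.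
- Against: A3 is a weak nucleophile next to the resorcinol-type benzo rings already in A2 (free C6 and C8 positions), so self-arylation would compete. Each new C2–O1 bond is a benzylic ether that the same Lewis acid can reopen. Three events on one molecule multiply any shortfall. The site-selective assembly of the 4-aryl links is only moved into the synthesis of A2, for which no short route is apparent.
- Comparison: on economy of the catechol rings and on setting three C2 centres by one principle this alternative is stronger. The chosen strategy instead sets each C2 with a catalyst on small or well-defined substrates and forms the critical A–B bond at a carbon marked by bromine.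

**Alternative 2:** The pyran ring of unit D is opened at O1–C2, back to the E-alkene A5, which bears a free ortho phenol and a blocking bromine. A5 itself arises by aromatic Claisen rearrangement of an aryl 1,3-disubstituted allyl ether, which relays chirality to C4. In the forward key step a Shi epoxidation of A5 and acid-mediated attack of the phenol at benzylic C2 would close the ring to A4.

- For: C4 of unit D is set by a stereospecific sigmatropic shift. On this point it is stronger than the face-selective cation capture used here in step 11.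
- Against: the epoxide of a 3,4-dialkoxystyrene ionises readily, so the inversion at C2 is not secured and 2,3-cis material would be expected. The free, electron-rich phenol has to survive a peroxymonosulfate oxidant. The Claisen step needs a stereodefined ether of a catechin-bound allylic alcohol and high temperature on a perbenzylated oligomer. The bromine is extra ballast. The route closes an end unit and leaves the B-versus-D site problem for unit A unanswered.
- Comparison: the chosen strategy offers a key step that forms no stereocentre and therefore cannot fail stereochemically. Units B and D come from one five-step intermediate.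

**Alternative 3:** The pyran ring of unit B is taken apart into three components: the phenol A7 (unit A carrying a resorcinol monoether at C4), the hindered aldehyde A8 (the C–D dimer formylated at C6 of the catechin ring) and the styrylboronate A9. In the forward key step an arylboronic acid template would join A7 and A8 at the ortho carbon, release an ortho-quinone methide, and A9 would add across it, giving A6 with boron at C3.

- For: three bonds, one ring and three stereocentres in one step, with the two halves of the molecule joined late. On convergence it is clearly stronger than the chosen, more linear end game.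
- Against: the quinone methide is planar, and its faces are distinguished only by remote stereocentres, so both enantiomeric series of unit B would be expected as a pair of diastereomers at the tetramer stage. A8 is a di-ortho-alkoxy benzaldehyde of low electrophilicity. The alkenylboronate is not an electron-rich partner for the heterodiene. A7 already contains a 4-arylfisetinidol whose site-selective synthesis is the problem to be solved.
- Comparison: the chosen strategy gives absolute control at every centre, by catalyst (C2 of A, B, D), by relay from C2 (C3, and C4 of A) or by the neighbouring acetate (C4 of B and D).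

Key step: step 20

Assumption 1: compounds 5 and 18 are treated as catalogue chemicals; each would otherwise come in one step from the corresponding 2,4-dihydroxy compound by selective benzylation of the non-chelated 4-hydroxyl.

Assumption 2: the (Sa,S,S) enantiomer of the phosphoramidite ligand L (from (S)-BINOL and bis[(S)-1-phenylethyl]amine) is taken to deliver the (S)-configured branched aryl ether; should the sense of induction be the opposite, the mirror-image ligand is used in steps 5 and 19.

## Route

Step 1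
Reactants: 1 caffeic acid
Product: 2 benzyl (E)-3-[3,4-bis(benzyloxy)phenyl]prop-2-enoate
Conditions: BnBr (3.5 equiv), K2CO3, DMF, 60 °C
Reagents that add atoms: benzyl bromide, BrCc1ccccc1
Why: Williamson-type alkylation; the carbonate base turns both phenols and the carboxylic acid into nucleophiles that displace bromide from benzyl bromide, and the E-alkene is not affected.

Step 2
Reactants: 2 benzyl (E)-3-[3,4-bis(benzyloxy)phenyl]prop-2-enoate
Product: 3 (E)-3-[3,4-bis(benzyloxy)phenyl]prop-2-en-1-ol
Conditions: i-Bu2AlH (3 equiv), CH2Cl2, −78 → 0 °C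
Reagents that add atoms: none
Why: 1,2-Reduction of a conjugated ester by i-Bu2AlH gives the allylic alcohol without touching the alkene or the benzyl ethers; the ester benzyl group leaves as benzyl alcohol.

Step 3
Reactants: 3 (E)-3-[3,4-bis(benzyloxy)phenyl]prop-2-en-1-ol
Product: 4 (E)-3-[3,4-bis(benzyloxy)phenyl]prop-2-en-1-yl methyl carbonate
Conditions: ClCO2Me, pyridine, CH2Cl2, 0 °C
Reagents that add atoms: methyl chloroformate, COC(Cl)=O
Why: Acylation of the primary allylic alcohol gives the linear carbonate, the standard ionisable partner for iridium-catalysed allylic substitution.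

Step 4
Reactants: 5 4-(benzyloxy)-2-hydroxybenzaldehyde
Product: 6 5-(benzyloxy)-2-ethenylphenol
Conditions: Ph3PCH3Br (2.5 equiv), KOt-Bu (2.5 equiv), THF, 0 °C → rt
Reagents that add atoms: methyltriphenylphosphonium bromide, C[P+](c1ccccc1)(c1ccccc1)c1ccccc1.[Br-]
Why: Wittig methylenation; the excess ylide takes up the phenol proton and the phenoxide aldehyde is still methylenated, as is routine for salicylaldehydes.

Step 5
Reactants: 6 5-(benzyloxy)-2-ethenylphenol; 4 (E)-3-[3,4-bis(benzyloxy)phenyl]prop-2-en-1-yl methyl carbonate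
Product: 7 4-(benzyloxy)-2-{[(1S)-1-[3,4-bis(benzyloxy)phenyl]prop-2-en-1-yl]oxy}-1-ethenylbenzene
Conditions: LiN(SiMe3)2 (1.0 equiv), [Ir(cod)Cl]2 (2 mol%), (Sa,S,S)-phosphoramidite L (4 mol%, pre-activated with n-PrNH2), THF, 50 °C
Reagents that add atoms: none
Why: Iridium-catalysed asymmetric allylic etherification: the cyclometallated iridium–phosphoramidite complex ionises the carbonate and the phenoxide attacks the aryl-substituted terminus of the allyl intermediate, giving the branched ether. The catalyst sets the (S) centre that becomes C2 of units B and D.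

Step 6
Reactants: 7 4-(benzyloxy)-2-{[(1S)-1-[3,4-bis(benzyloxy)phenyl]prop-2-en-1-yl]oxy}-1-ethenylbenzene
Product: 8 (2S)-7-(benzyloxy)-2-[3,4-bis(benzyloxy)phenyl]-2H-chromene
Conditions: RuCl2(H2IMes)(PCy3)(=CHPh) (second-generation Grubbs catalyst, 3 mol%), CH2Cl2, 40 °C
Reagents that add atoms: none
Why: Ring-closing metathesis of two monosubstituted alkenes held ortho to each other closes the pyran ring with loss of ethene; C2 is not involved and keeps its configuration.

Step 7
Reactants: 8 (2S)-7-(benzyloxy)-2-[3,4-bis(benzyloxy)phenyl]-2H-chromene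
Product: 9 (2R,3S,4S)-7-(benzyloxy)-2-[3,4-bis(benzyloxy)phenyl]chromane-3,4-diol (2,3-trans-3,4-cis)
Conditions: OsO4 (3 mol%), N-methylmorpholine N-oxide (1.5 equiv), acetone/H2O, rt
Reagents that add atoms: osmium tetroxide (catalytic oxygen carrier), O=[Os](=O)(=O)=O; N-methylmorpholine N-oxide, C[N+]1([O-])CCOCC1; water, O
Why: Upjohn dihydroxylation; OsO4 adds to the C3=C4 bond in a concerted syn manner on the face away from the C2 aryl group. This sets C3 trans to the aryl group; the C4 hydroxyl is only a leaving group later.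

Step 8
Reactants: 9 (2R,3S,4S)-7-(benzyloxy)-2-[3,4-bis(benzyloxy)phenyl]chromane-3,4-diol
Product: 10 (2R,3R,4S)-7-(benzyloxy)-2-[3,4-bis(benzyloxy)phenyl]chromane-3,4-diyl diacetate
Conditions: Ac2O, pyridine, DMAP (cat.), CH2Cl2, rt
Reagents that add atoms: acetic anhydride, CC(=O)OC(C)=O
Why: Acetylation of both hydroxyls places a leaving group at benzylic C4 and a participating group at C3.

Step 9
Reactants: 10 (2R,3R,4S)-7-(benzyloxy)-2-[3,4-bis(benzyloxy)phenyl]chromane-3,4-diyl diacetate
Product: 11 (2R,3R,4S)-7-(benzyloxy)-2-[3,4-bis(benzyloxy)phenyl]-6-bromochromane-3,4-diyl diacetate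
Conditions: NBS (1.05 equiv), MeCN/CH2Cl2, −20 → 0 °C, dark
Reagents that add atoms: N-bromosuccinimide, O=C1CCC(=O)N1Br
Why: Electrophilic aromatic bromination at C6, which is para to O1 and ortho to the 7-benzyloxy group. C8 lies between two oxygens and the catechol ring is activated by only one para oxygen per position, so the resorcinol-type carbon should react first.

Step 10
Reactants: 12 (+)-catechin
Product: 13 5,7,3',4'-tetra-O-benzyl-(+)-catechin
Conditions: BnBr (4.4 equiv), K2CO3, DMF, 0 °C → rt
Reagents that add atoms: benzyl bromide, BrCc1ccccc1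
Why: Williamson benzylation of the four phenols; the carbonate base does not deprotonate the secondary C3 hydroxyl, which stays free.

Step 11
Reactants: 10 (2R,3R,4S)-7-(benzyloxy)-2-[3,4-bis(benzyloxy)phenyl]chromane-3,4-diyl diacetate; 13 5,7,3',4'-tetra-O-benzyl-(+)-catechin
Product: 14 3-O-acetyl-7,3',4'-tri-O-benzylfisetinidol-(4→8)-5,7,3',4'-tetra-O-benzylcatechin (upper unit 2,3-trans-3,4-trans; catechin 3-OH free)
Conditions: 13 (3 equiv), Me3SiOSO2CF3 (0.3 equiv), CH2Cl2, −78 → −30 °C
Reagents that add atoms: none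
Why: Friedel–Crafts-type interflavanyl coupling: the Lewis acid ionises the C4 acetate to a benzylic cation stabilised by O1 and the 7-benzyloxy group, and the C3 acetate bridges it on the face of the C3 oxygen. C8 of 13, its most nucleophilic carbon, therefore attacks trans to C3–O, which sets C4 of unit D. The excess of 13 suppresses self-condensation of 10.

Step 12
Reactants: 14 D–C dimer (as named in step 11); 11 (2R,3R,4S)-7-(benzyloxy)-2-[3,4-bis(benzyloxy)phenyl]-6-bromochromane-3,4-diyl diacetate
Product: 15 6-bromo-3-O-acetyl-7,3',4'-tri-O-benzylfisetinidol-(4→6)-5,7,3',4'-tetra-O-benzylcatechin-(8←4)-3-O-acetyl-7,3',4'-tri-O-benzylfisetinidol (both fisetinidol units 2,3-trans-3,4-trans)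
Conditions: 11 (1.5 equiv), Me3SiOSO2CF3 (0.5 equiv), CH2Cl2, −40 → 0 °C
Reagents that add atoms: none
Why: Same coupling type; C6 of the catechin ring is the only phloroglucinol-type carbon left in 14 and is far more nucleophilic than the resorcinol-type ring of unit D. The C3 acetate of 11 again directs attack trans to it and sets C4 of unit B. The bromine blocks the nucleophilic C6 of 11, and the 5-deoxy C4–C8 bond of 14 resists re-ionisation.

Step 13
Reactants: 15 trimer diacetate (as named in step 12)
Product: 16 6-bromo-7,3',4'-tri-O-benzylfisetinidol-(4→6)-5,7,3',4'-tetra-O-benzylcatechin-(8←4)-7,3',4'-tri-O-benzylfisetinidol (three free 3-hydroxyls)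
Conditions: K2CO3 (0.5 equiv), MeOH/THF, rt
Reagents that add atoms: none
Why: Base-catalysed transesterification with methanol removes both acetates; aryl bromide, benzyl ethers and stereocentres are inert to methoxide at room temperature.

Step 14
Reactants: 16 trimer triol (as named in step 13)
Product: 17 perbenzylated B–C–D trimer bromide (16 with all three 3-hydroxyls benzylated; thirteen benzyl ethers, bromine at C6 of unit B)
Conditions: NaH (6 equiv), BnBr (6 equiv), Bu4NI (cat.), DMF, 0 °C → rt
Reagents that add atoms: benzyl bromide, BrCc1ccccc1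
Why: Williamson etherification of the three secondary alkoxides; iodide catalysis helps at the hindered C3 positions, and no base-labile group remains for the later steps.

Step 15
Reactants: 18 1-[4-(benzyloxy)-2-hydroxyphenyl]ethanone
Product: 19 1-[4-(benzyloxy)-2-(triisopropylsilyloxy)phenyl]ethanone
Conditions: i-Pr3SiCl, imidazole, DMAP (cat.), DMF, 40 °C
Reagents that add atoms: chlorotriisopropylsilane, CC(C)[Si](Cl)(C(C)C)C(C)C
Why: Silylation of the chelated phenol; the bulky triisopropylsilyl ether is chosen because it withstands alkoxide base better than smaller silyl ethers and is removed by fluoride without touching benzyl ethers.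

Step 16
Reactants: 19 1-[4-(benzyloxy)-2-(triisopropylsilyloxy)phenyl]ethanone
Product: 20 N'-{1-[4-(benzyloxy)-2-(triisopropylsilyloxy)phenyl]ethylidene}-4-methylbenzenesulfonohydrazide
Conditions: TsNHNH2 (1.1 equiv), MeOH, 50 °C
Reagents that add atoms: 4-methylbenzenesulfonohydrazide, Cc1ccc(cc1)S(=O)(=O)NN
Why: Condensation of the ketone with the sulfonyl hydrazide gives the tosylhydrazone with loss of water; its geometry is of no consequence for the next step.

Step 17
Reactants: 17 perbenzylated B–C–D trimer bromide; 20 tosylhydrazone (as named in step 16)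
Product: 21 trimer carrying at C6 of unit B a 1-[4-(benzyloxy)-2-(triisopropylsilyloxy)phenyl]ethenyl group
Conditions: 20 (1.5 equiv), Pd2(dba)3 (2.5 mol%), XPhos (10 mol%), LiOt-Bu (3.5 equiv), 1,4-dioxane, 100 °C
Reagents that add atoms: none
Why: Barluenga coupling: base converts the hydrazone into a diazoalkane, which forms a carbene on the arylpalladium bromide obtained by oxidative addition of 17 to zerovalent palladium. Migration of the aryl group to the carbene carbon and β-hydride elimination from the methyl group give the 1,1-diarylethene, and the bromine fixes the bond at C6 of unit B.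

Step 18
Reactants: 21 silyl-protected diarylethene (as named in step 17)
Product: 22 trimer carrying at C6 of unit B a 1-[4-(benzyloxy)-2-hydroxyphenyl]ethenyl group
Conditions: Bu4NF (1.2 equiv), THF, 0 °C; aq. NH4Cl
Reagents that add atoms: none
Why: Fluoride cleaves the aryl silyl ether under non-acidic conditions, so the acid-sensitive electron-rich diarylethene and the benzyl ethers are left alone.

Step 19
Reactants: 22 phenol (as named in step 18); 4 (E)-3-[3,4-bis(benzyloxy)phenyl]prop-2-en-1-yl methyl carbonate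
Product: 23 perbenzylated metathesis precursor: 22 etherified at the phenol oxygen with the (1S)-1-[3,4-bis(benzyloxy)phenyl]prop-2-en-1-yl group
Conditions: 4 (1.5 equiv), LiN(SiMe3)2 (1.0 equiv), [Ir(cod)Cl]2 (4 mol%), (Sa,S,S)-phosphoramidite L (8 mol%, pre-activated with n-PrNH2), THF, 50 °C
Reagents that add atoms: none
Why: Same iridium-catalysed asymmetric allylic etherification as in step 5; one equivalent of base deprotonates only the phenol. The catalyst, not the remote stereocentres of the trimer, sets the (S) ether carbon that becomes C2 of unit A.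

Step 20
Reactants: 23 perbenzylated metathesis precursor
Product: 24 protected tetraflavanoid in which unit A is a (2S)-7-(benzyloxy)-2-[3,4-bis(benzyloxy)phenyl]-2H-chromen-4-yl group on C6 of unit B
Conditions: RuCl2(H2IMes)(=CH–C6H4-2-Oi-Pr) (second-generation Hoveyda–Grubbs catalyst, 10 mol% in portions), 1,4-benzoquinone (20 mol%), toluene (0.003 M), 80 °C, argon purge
Reagents that add atoms: none
Why: Ring-closing metathesis: the ruthenium alkylidene first exchanges onto the unhindered vinyl group of the allyl ether, and the new carbene adds across the 1,1-diarylethene in an intramolecular [2+2] cycloaddition; cycloreversion of the ruthenacyclobutane releases the C3=C4 alkene of unit A and a ruthenium methylidene, which carries the chain with loss of ethene. The closest known reaction type is the metathesis of aryl allyl ethers bearing an ortho alkenyl group to 2H-chromenes, as in step 6, here with a 1-aryl-substituted vinyl partner that gives a trisubstituted ring alkene. The pyran ring of unit A is closed as a six-membered ring by forming an endocyclic double bond between two alkene carbons already linked through the ether oxygen and the arene. No stereocentre is formed; C2 of unit A is next to the reacting alkene but is not part of the mechanism, and the ten stereocentres of units B, C and D are remote. The step needs ring closure over intermolecular metathesis, which high dilution, the ortho arrangement of the two alkenes and the inability of the diarylethene to homodimerise should secure. It also needs freedom from double-bond migration in the allyl ether, for which 1,4-benzoquinone is added to intercept ruthenium hydrides. The phosphine-free chelated catalyst is chosen because it tolerates the temperature a 1,1-disubstituted alkene demands, and conjugation of the new alkene with both arenes together with loss of ethene makes the closure irreversible.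

Step 21
Reactants: 24 protected tetraflavanoid with the 2H-chromene unit A
Product: 26 hexadeca-O-benzyl ether of 27 with free C3 hydroxyl in unit A, via unit A C3-alkylborane 25 (not isolated)
Conditions: BH3·SMe2 (5 equiv), THF, 0 °C → rt; then NaBO3·4H2O, THF/H2O, rt
Reagents that add atoms: sodium perborate, O=BO[O-].[Na+]
Why: Hydroboration–oxidation: H and B add syn through a four-centre transition state, boron to the less substituted C3 and hydrogen to the diaryl-substituted C4, on the face away from the C2 aryl group. Oxidation with retention then gives the C3 hydroxyl trans to the C2 aryl group and the C4 aryl group trans to the hydroxyl, so C2 sets C3 and C4.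

Step 22
Reactants: 26 hexadeca-O-benzyl ether of 27
Product: 27 CNP0263622.1, fisetinidol-(4→6)-fisetinidol-(4→6)-catechin-(8←4)-fisetinidol (all fisetinidol units 2,3-trans-3,4-trans)
Conditions: H2 (1 atm), Pd(OH)2/C, THF/MeOH/H2O, rt
Reagents that add atoms: none
Why: Hydrogenolysis of the sixteen benzyl ethers over Pd(OH)2/C; the cyclic benzylic O1–C2 ethers and the C4–aryl bonds of flavans are not cleaved under these mild conditions, and no stereocentre is touched.

## Compound list

1 | caffeic acid | OC(=O)/C=C/c1ccc(O)c(O)c1 | starting material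
2 | benzyl (E)-3-[3,4-bis(benzyloxy)phenyl]prop-2-enoate | O=C(OCc1ccccc1)/C=C/c1ccc(OCc2ccccc2)c(OCc2ccccc2)c1 | intermediate
3 | (E)-3-[3,4-bis(benzyloxy)phenyl]prop-2-en-1-ol | OC/C=C/c1ccc(OCc2ccccc2)c(OCc2ccccc2)c1 | intermediate
4 | (E)-3-[3,4-bis(benzyloxy)phenyl]prop-2-en-1-yl methyl carbonate | COC(=O)OC/C=C/c1ccc(OCc2ccccc2)c(OCc2ccccc2)c1 | intermediate
5 | 4-(benzyloxy)-2-hydroxybenzaldehyde | O=Cc1ccc(OCc2ccccc2)cc1O | starting material
6 | 5-(benzyloxy)-2-ethenylphenol | C=Cc1ccc(OCc2ccccc2)cc1O | intermediate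
7 | 4-(benzyloxy)-2-{[(1S)-1-[3,4-bis(benzyloxy)phenyl]prop-2-en-1-yl]oxy}-1-ethenylbenzene | C=C[C@@H](c1ccc(OCc2ccccc2)c(OCc2ccccc2)c1)Oc1cc(OCc2ccccc2)ccc1C=C | intermediate
8 | (2S)-7-(benzyloxy)-2-[3,4-bis(benzyloxy)phenyl]-2H-chromene | O1[C@H](c2ccc(OCc3ccccc3)c(OCc3ccccc3)c2)C=Cc2ccc(OCc3ccccc3)cc12 | intermediate
9 | (2R,3S,4S)-7-(benzyloxy)-2-[3,4-bis(benzyloxy)phenyl]chromane-3,4-diol | O1[C@H](c2ccc(OCc3ccccc3)c(OCc3ccccc3)c2)[C@@H](O)[C@@H](O)c2ccc(OCc3ccccc3)cc12 | intermediate
10 | (2R,3R,4S)-7-(benzyloxy)-2-[3,4-bis(benzyloxy)phenyl]chromane-3,4-diyl diacetate | O1[C@H](c2ccc(OCc3ccccc3)c(OCc3ccccc3)c2)[C@@H](OC(C)=O)[C@@H](OC(C)=O)c2ccc(OCc3ccccc3)cc12 | intermediate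
11 | (2R,3R,4S)-7-(benzyloxy)-2-[3,4-bis(benzyloxy)phenyl]-6-bromochromane-3,4-diyl diacetate | O1[C@H](c2ccc(OCc3ccccc3)c(OCc3ccccc3)c2)[C@@H](OC(C)=O)[C@@H](OC(C)=O)c2cc(Br)c(OCc3ccccc3)cc12 | intermediate
12 | (+)-catechin | Oc1cc(O)c2c(c1)O[C@H](c1ccc(O)c(O)c1)[C@@H](O)C2 | starting material
13 | 5,7,3',4'-tetra-O-benzyl-(+)-catechin | O(Cc1ccccc1)c1cc(OCc3ccccc3)c2c(c1)O[C@H](c1ccc(OCc3ccccc3)c(OCc3ccccc3)c1)[C@@H](O)C2 | intermediate
14 | 3-O-acetyl-7,3',4'-tri-O-benzylfisetinidol-(4→8)-5,7,3',4'-tetra-O-benzylcatechin | c1c(OCc5ccccc5)c2c(c([C@@H]3c4ccc(OCc5ccccc5)cc4O[C@H](c4ccc(OCc5ccccc5)c(OCc5ccccc5)c4)[C@H]3OC(C)=O)c1OCc5ccccc5)O[C@H](c1ccc(OCc5ccccc5)c(OCc5ccccc5)c1)[C@@H](O)C2 | intermediate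
15 | 6-bromo-3-O-acetyl-tri-O-benzylfisetinidol-(4→6)-tetra-O-benzylcatechin-(8←4)-3-O-acetyl-tri-O-benzylfisetinidol | Brc1cc2c(cc1OCc5ccccc5)O[C@H](c1ccc(OCc5ccccc5)c(OCc5ccccc5)c1)[C@@H](OC(C)=O)[C@@H]2c1c(OCc5ccccc5)c2c(c([C@@H]3c4ccc(OCc5ccccc5)cc4O[C@H](c4ccc(OCc5ccccc5)c(OCc5ccccc5)c4)[C@H]3OC(C)=O)c1OCc5ccccc5)O[C@H](c1ccc(OCc5ccccc5)c(OCc5ccccc5)c1)[C@@H](O)C2 | intermediate
16 | B–C–D trimer bromide with three free 3-hydroxyls | Brc1cc2c(cc1OCc5ccccc5)O[C@H](c1ccc(OCc5ccccc5)c(OCc5ccccc5)c1)[C@@H](O)[C@@H]2c1c(OCc5ccccc5)c2c(c([C@@H]3c4ccc(OCc5ccccc5)cc4O[C@H](c4ccc(OCc5ccccc5)c(OCc5ccccc5)c4)[C@H]3O)c1OCc5ccccc5)O[C@H](c1ccc(OCc5ccccc5)c(OCc5ccccc5)c1)[C@@H](O)C2 | intermediate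
17 | perbenzylated B–C–D trimer bromide | Brc1cc2c(cc1OCc5ccccc5)O[C@H](c1ccc(OCc5ccccc5)c(OCc5ccccc5)c1)[C@@H](OCc5ccccc5)[C@@H]2c1c(OCc5ccccc5)c2c(c([C@@H]3c4ccc(OCc5ccccc5)cc4O[C@H](c4ccc(OCc5ccccc5)c(OCc5ccccc5)c4)[C@H]3OCc5ccccc5)c1OCc5ccccc5)O[C@H](c1ccc(OCc5ccccc5)c(OCc5ccccc5)c1)[C@@H](OCc5ccccc5)C2 | intermediate
18 | 1-[4-(benzyloxy)-2-hydroxyphenyl]ethanone | CC(=O)c1ccc(OCc2ccccc2)cc1O | starting material
19 | 1-[4-(benzyloxy)-2-(triisopropylsilyloxy)phenyl]ethanone | CC(=O)c1ccc(OCc2ccccc2)cc1O[Si](C(C)C)(C(C)C)C(C)C | intermediate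
20 | N'-{1-[4-(benzyloxy)-2-(triisopropylsilyloxy)phenyl]ethylidene}-4-methylbenzenesulfonohydrazide (drawn E) | C/C(=N\NS(=O)(=O)c1ccc(C)cc1)c1ccc(OCc2ccccc2)cc1O[Si](C(C)C)(C(C)C)C(C)C | intermediate
21 | trimer with 1-[4-(benzyloxy)-2-(triisopropylsilyloxy)phenyl]ethenyl at C6 of unit B | CC(C)[Si](C(C)C)(C(C)C)Oc1cc(OCc5ccccc5)ccc1C(=C)c1cc2c(cc1OCc5ccccc5)O[C@H](c1ccc(OCc5ccccc5)c(OCc5ccccc5)c1)[C@@H](OCc5ccccc5)[C@@H]2c1c(OCc5ccccc5)c2c(c([C@@H]3c4ccc(OCc5ccccc5)cc4O[C@H](c4ccc(OCc5ccccc5)c(OCc5ccccc5)c4)[C@H]3OCc5ccccc5)c1OCc5ccccc5)O[C@H](c1ccc(OCc5ccccc5)c(OCc5ccccc5)c1)[C@@H](OCc5ccccc5)C2 | intermediate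
22 | trimer with 1-[4-(benzyloxy)-2-hydroxyphenyl]ethenyl at C6 of unit B | Oc1cc(OCc5ccccc5)ccc1C(=C)c1cc2c(cc1OCc5ccccc5)O[C@H](c1ccc(OCc5ccccc5)c(OCc5ccccc5)c1)[C@@H](OCc5ccccc5)[C@@H]2c1c(OCc5ccccc5)c2c(c([C@@H]3c4ccc(OCc5ccccc5)cc4O[C@H](c4ccc(OCc5ccccc5)c(OCc5ccccc5)c4)[C@H]3OCc5ccccc5)c1OCc5ccccc5)O[C@H](c1ccc(OCc5ccccc5)c(OCc5ccccc5)c1)[C@@H](OCc5ccccc5)C2 | intermediate
23 | perbenzylated metathesis precursor ((1S)-1-arylallyl ether of 22) | C=C[C@@H](c1ccc(OCc5ccccc5)c(OCc5ccccc5)c1)Oc1cc(OCc5ccccc5)ccc1C(=C)c1cc2c(cc1OCc5ccccc5)O[C@H](c1ccc(OCc5ccccc5)c(OCc5ccccc5)c1)[C@@H](OCc5ccccc5)[C@@H]2c1c(OCc5ccccc5)c2c(c([C@@H]3c4ccc(OCc5ccccc5)cc4O[C@H](c4ccc(OCc5ccccc5)c(OCc5ccccc5)c4)[C@H]3OCc5ccccc5)c1OCc5ccccc5)O[C@H](c1ccc(OCc5ccccc5)c(OCc5ccccc5)c1)[C@@H](OCc5ccccc5)C2 | intermediate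
24 | protected tetraflavanoid with unit A as 2,4-diaryl-2H-chromene | C(c5ccccc5)Oc1ccc2c(c1)O[C@H](c1ccc(OCc5ccccc5)c(OCc5ccccc5)c1)C=C2c1cc2c(cc1OCc5ccccc5)O[C@H](c1ccc(OCc5ccccc5)c(OCc5ccccc5)c1)[C@@H](OCc5ccccc5)[C@@H]2c1c(OCc5ccccc5)c2c(c([C@@H]3c4ccc(OCc5ccccc5)cc4O[C@H](c4ccc(OCc5ccccc5)c(OCc5ccccc5)c4)[C@H]3OCc5ccccc5)c1OCc5ccccc5)O[C@H](c1ccc(OCc5ccccc5)c(OCc5ccccc5)c1)[C@@H](OCc5ccccc5)C2 | intermediate
25 | unit A C3-alkylborane (drawn as the monoalkylborane) | C(c5ccccc5)Oc1ccc2c(c1)O[C@H](c1ccc(OCc5ccccc5)c(OCc5ccccc5)c1)[C@@H](B)[C@@H]2c1cc2c(cc1OCc5ccccc5)O[C@H](c1ccc(OCc5ccccc5)c(OCc5ccccc5)c1)[C@@H](OCc5ccccc5)[C@@H]2c1c(OCc5ccccc5)c2c(c([C@@H]3c4ccc(OCc5ccccc5)cc4O[C@H](c4ccc(OCc5ccccc5)c(OCc5ccccc5)c4)[C@H]3OCc5ccccc5)c1OCc5ccccc5)O[C@H](c1ccc(OCc5ccccc5)c(OCc5ccccc5)c1)[C@@H](OCc5ccccc5)C2 | intermediate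
26 | hexadeca-O-benzyl ether of 27 with free C3 hydroxyl in unit A | C(c5ccccc5)Oc1ccc2c(c1)O[C@H](c1ccc(OCc5ccccc5)c(OCc5ccccc5)c1)[C@@H](O)[C@@H]2c1cc2c(cc1OCc5ccccc5)O[C@H](c1ccc(OCc5ccccc5)c(OCc5ccccc5)c1)[C@@H](OCc5ccccc5)[C@@H]2c1c(OCc5ccccc5)c2c(c([C@@H]3c4ccc(OCc5ccccc5)cc4O[C@H](c4ccc(OCc5ccccc5)c(OCc5ccccc5)c4)[C@H]3OCc5ccccc5)c1OCc5ccccc5)O[C@H](c1ccc(OCc5ccccc5)c(OCc5ccccc5)c1)[C@@H](OCc5ccccc5)C2 | intermediate
27 | CNP0263622.1 | Oc1ccc2c(c1)O[C@H](c1ccc(O)c(O)c1)[C@@H](O)[C@@H]2c1cc2c(cc1O)O[C@H](c1ccc(O)c(O)c1)[C@@H](O)[C@@H]2c1c(O)c2c(c([C@@H]3c4ccc(O)cc4O[C@H](c4ccc(O)c(O)c4)[C@H]3O)c1O)O[C@H](c1ccc(O)c(O)c1)[C@@H](O)C2 | target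

## Step count and least certain steps

Total: 22 steps. Longest linear sequence: 17 steps (from 1: steps 1–3, 5–9, 12–14, 17–22).

**Step 20 (key step).** The most likely failure is slow closure onto the 1,1-diarylethene, whose two aryl groups each carry an ortho substituent. During a long reaction time the catalyst decomposes to ruthenium hydrides, the allyl ether isomerises to an enol ether, and the C2 centre or the ring size is lost.

Fallback: form the C4(A)–C6(B) bond by carbonyl addition. Trimer bromide 17 would be converted by bromine–lithium exchange (t-BuLi, THF, −78 °C) and transmetallation with CeCl3 into an arylcerium reagent. This would be added to the flavanone (2S)-7-(benzyloxy)-2-[3,4-bis(benzyloxy)phenyl]chroman-4-one F1. F1 would be prepared by palladium-catalysed asymmetric conjugate addition of 3,4-bis(benzyloxy)phenylboronic acid to 7-(benzyloxy)chromen-4-one (Pd(OCOCF3)2 with the pyridine–oxazoline ligand enantiomer that gives the 2S product). The addition would give the tertiary 4-aryl-flavan-4-ol F2 as a mixture of C4 epimers. Dehydration with MsCl/Et3N, possible only towards C3, would return to the route at 24.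

**Step 19.** The phenoxide of 22 is hindered by the ortho diarylethene and the trimer behind it, so attack on the allyl–iridium intermediate may be slow. The electron-rich branched ether can meanwhile be re-ionised by the catalyst, which erodes the configuration at the ether carbon and the branched selectivity.

Fallback: set the ether centre on a small molecule first. Ketone 18 would be etherified with 4 under the conditions of step 5 to give 1-[4-(benzyloxy)-2-{[(1S)-1-[3,4-bis(benzyloxy)phenyl]prop-2-en-1-yl]oxy}phenyl]ethanone F3. The arylcerium reagent made from 17 (t-BuLi, then CeCl3, THF, −78 °C) would add to F3 to give the tertiary 1,1-diarylethanol F4 as a mixture of carbinol epimers. Dehydration with MsCl/Et3N at 0 °C, which avoids both palladium and acid, would return to the route at 23.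

**Step 12.** The carbon to be attacked lies between two benzyloxy groups and next to the bulky C8 substituent. The cation may instead be captured by the resorcinol-type ring of unit D, or it may react without full guidance by the C3 acetate, giving 3,4-cis material.

Fallback: reverse the order with a removable block. Benzylated catechin 13 would be iodinated at C8 (N-iodosuccinimide, CH2Cl2) to give 8-iodo-5,7,3',4'-tetra-O-benzylcatechin F5. Coupling of F5, in excess, with 11 under the conditions of step 11 can only occur at C6 and would give 6-bromo-3-O-acetyl-tri-O-benzylfisetinidol-(4→6)-8-iodo-tetra-O-benzylcatechin F6. Selective iodine–magnesium exchange (i-PrMgCl·LiCl, THF, −40 °C, then MeOH), which leaves the aryl bromide alone, would give 6-bromo-3-O-acetyl-tri-O-benzylfisetinidol-(4→6)-tetra-O-benzylcatechin F7. Coupling of F7 with 10 at the now free, favoured C8 would return to the route at 15.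

**Step 21.** The alkylborane 25 has boron β to the ring oxygen, so elimination with the aryloxide as leaving group (ring opening) may compete if the hindered trisubstituted alkene reacts only on warming. Addition from the face of the C2 aryl group is a lesser risk.

Fallback: copper-catalysed borylcupration–protonation (CuCl, Xantphos, NaOt-Bu, bis(pinacolato)diboron, MeOH, THF) of 24. Copper goes to the benzylic C4 and boron to C3, again syn and anti to the C2 aryl group. This would give the unit A C3 pinacol boronate of the protected tetraflavanoid F8, a boronic ester that is not Lewis acidic enough to eliminate. Oxidation with NaBO3 would return to the route at 26.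

**Step 17.** The aryl bromide is electron-rich and ortho-substituted and the carbene partner carries a bulky ortho silyloxy group, so oxidative addition and aryl migration may be slower than base-induced decomposition of the diazoalkane or loss of the silyl group.

Fallback: Suzuki–Miyaura coupling with a preformed alkenyl partner. Ketone 19 would be converted (KN(SiMe3)2, PhN(SO2CF3)2, THF, −78 °C) into the enol triflate 1-[4-(benzyloxy)-2-(triisopropylsilyloxy)phenyl]ethenyl trifluoromethanesulfonate F9. Borylation (bis(pinacolato)diboron, PdCl2(PPh3)2, KOPh, toluene, 50 °C) would give 2-{1-[4-(benzyloxy)-2-(triisopropylsilyloxy)phenyl]ethenyl}-4,4,5,5-tetramethyl-1,3,2-dioxaborolane F10. Coupling of F10 with 17 (Pd(OAc)2, SPhos, K3PO4, toluene/H2O, 80 °C) would return to the route at 21.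

## Further compounds

F1 | step 20 | (2S)-7-(benzyloxy)-2-[3,4-bis(benzyloxy)phenyl]chroman-4-one | O=C1C[C@@H](c2ccc(OCc3ccccc3)c(OCc3ccccc3)c2)Oc2cc(OCc3ccccc3)ccc12
F2 | step 20 | protected tetraflavanoid with unit A as 4-aryl-flavan-4-ol (C4 epimers) | C(c5ccccc5)Oc1ccc2c(c1)O[C@H](c1ccc(OCc5ccccc5)c(OCc5ccccc5)c1)CC2(O)c1cc2c(cc1OCc5ccccc5)O[C@H](c1ccc(OCc5ccccc5)c(OCc5ccccc5)c1)[C@@H](OCc5ccccc5)[C@@H]2c1c(OCc5ccccc5)c2c(c([C@@H]3c4ccc(OCc5ccccc5)cc4O[C@H](c4ccc(OCc5ccccc5)c(OCc5ccccc5)c4)[C@H]3OCc5ccccc5)c1OCc5ccccc5)O[C@H](c1ccc(OCc5ccccc5)c(OCc5ccccc5)c1)[C@@H](OCc5ccccc5)C2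
F3 | step 19 | 1-[4-(benzyloxy)-2-{[(1S)-1-[3,4-bis(benzyloxy)phenyl]prop-2-en-1-yl]oxy}phenyl]ethanone | C=C[C@@H](c1ccc(OCc2ccccc2)c(OCc2ccccc2)c1)Oc1cc(OCc2ccccc2)ccc1C(C)=O
F4 | step 19 | tertiary 1,1-diarylethanol from F3 and the trimer (carbinol epimers) | C=C[C@@H](c1ccc(OCc5ccccc5)c(OCc5ccccc5)c1)Oc1cc(OCc5ccccc5)ccc1C(C)(O)c1cc2c(cc1OCc5ccccc5)O[C@H](c1ccc(OCc5ccccc5)c(OCc5ccccc5)c1)[C@@H](OCc5ccccc5)[C@@H]2c1c(OCc5ccccc5)c2c(c([C@@H]3c4ccc(OCc5ccccc5)cc4O[C@H](c4ccc(OCc5ccccc5)c(OCc5ccccc5)c4)[C@H]3OCc5ccccc5)c1OCc5ccccc5)O[C@H](c1ccc(OCc5ccccc5)c(OCc5ccccc5)c1)[C@@H](OCc5ccccc5)C2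
F5 | step 12 | 8-iodo-5,7,3',4'-tetra-O-benzylcatechin | O(Cc1ccccc1)c1cc(OCc3ccccc3)c2c(c1I)O[C@H](c1ccc(OCc3ccccc3)c(OCc3ccccc3)c1)[C@@H](O)C2
F6 | step 12 | 6-bromo-3-O-acetyl-tri-O-benzylfisetinidol-(4→6)-8-iodo-tetra-O-benzylcatechin | Brc1cc2c(cc1OCc5ccccc5)O[C@H](c1ccc(OCc5ccccc5)c(OCc5ccccc5)c1)[C@@H](OC(C)=O)[C@@H]2c1c(OCc5ccccc5)c2c(c(I)c1OCc5ccccc5)O[C@H](c1ccc(OCc5ccccc5)c(OCc5ccccc5)c1)[C@@H](O)C2
F7 | step 12 | 6-bromo-3-O-acetyl-tri-O-benzylfisetinidol-(4→6)-tetra-O-benzylcatechin | Brc1cc2c(cc1OCc5ccccc5)O[C@H](c1ccc(OCc5ccccc5)c(OCc5ccccc5)c1)[C@@H](OC(C)=O)[C@@H]2c1c(OCc5ccccc5)c2c(cc1OCc5ccccc5)O[C@H](c1ccc(OCc5ccccc5)c(OCc5ccccc5)c1)[C@@H](O)C2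
F8 | step 21 | unit A C3 pinacol boronate of the protected tetraflavanoid | C(c5ccccc5)Oc1ccc2c(c1)O[C@H](c1ccc(OCc5ccccc5)c(OCc5ccccc5)c1)[C@@H](B6OC(C)(C)C(C)(C)O6)[C@@H]2c1cc2c(cc1OCc5ccccc5)O[C@H](c1ccc(OCc5ccccc5)c(OCc5ccccc5)c1)[C@@H](OCc5ccccc5)[C@@H]2c1c(OCc5ccccc5)c2c(c([C@@H]3c4ccc(OCc5ccccc5)cc4O[C@H](c4ccc(OCc5ccccc5)c(OCc5ccccc5)c4)[C@H]3OCc5ccccc5)c1OCc5ccccc5)O[C@H](c1ccc(OCc5ccccc5)c(OCc5ccccc5)c1)[C@@H](OCc5ccccc5)C2
F9 | step 17 | 1-[4-(benzyloxy)-2-(triisopropylsilyloxy)phenyl]ethenyl trifluoromethanesulfonate | C=C(OS(=O)(=O)C(F)(F)F)c1ccc(OCc2ccccc2)cc1O[Si](C(C)C)(C(C)C)C(C)C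
F10 | step 17 | 2-{1-[4-(benzyloxy)-2-(triisopropylsilyloxy)phenyl]ethenyl}-4,4,5,5-tetramethyl-1,3,2-dioxaborolane | C=C(B1OC(C)(C)C(C)(C)O1)c1ccc(OCc2ccccc2)cc1O[Si](C(C)C)(C(C)C)C(C)C
A1 | alternative 1 | protected tetraflavanoid with C3 acetates in units A, B and D | C(c5ccccc5)Oc1ccc2c(c1)O[C@H](c1ccc(OCc5ccccc5)c(OCc5ccccc5)c1)[C@@H](OC(C)=O)[C@@H]2c1cc2c(cc1OCc5ccccc5)O[C@H](c1ccc(OCc5ccccc5)c(OCc5ccccc5)c1)[C@@H](OC(C)=O)[C@@H]2c1c(OCc5ccccc5)c2c(c([C@@H]3c4ccc(OCc5ccccc5)cc4O[C@H](c4ccc(OCc5ccccc5)c(OCc5ccccc5)c4)[C@H]3OC(C)=O)c1OCc5ccccc5)O[C@H](c1ccc(OCc5ccccc5)c(OCc5ccccc5)c1)[C@@H](OCc5ccccc5)C2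
A2 | alternative 1 | tris-lactol acetate core (C2 acetates in units A, B and D, anomeric configuration open) | C(c5ccccc5)Oc1ccc2c(c1)OC(OC(C)=O)[C@@H](OC(C)=O)[C@@H]2c1cc2c(cc1OCc5ccccc5)OC(OC(C)=O)[C@@H](OC(C)=O)[C@@H]2c1c(OCc5ccccc5)c2c(c([C@@H]3c4ccc(OCc5ccccc5)cc4OC(OC(C)=O)[C@H]3OC(C)=O)c1OCc5ccccc5)O[C@H](c1ccc(OCc5ccccc5)c(OCc5ccccc5)c1)[C@@H](OCc5ccccc5)C2
A3 | alternative 1 | 1,2-bis(benzyloxy)benzene | c1ccc(OCc2ccccc2)c(OCc2ccccc2)c1
A4 | alternative 2 | protected tetraflavanoid with free C3 hydroxyl and bromine at C8 of unit D | C(c5ccccc5)Oc1ccc2c(c1)O[C@H](c1ccc(OCc5ccccc5)c(OCc5ccccc5)c1)[C@@H](OCc5ccccc5)[C@@H]2c1cc2c(cc1OCc5ccccc5)O[C@H](c1ccc(OCc5ccccc5)c(OCc5ccccc5)c1)[C@@H](OCc5ccccc5)[C@@H]2c1c(OCc5ccccc5)c2c(c([C@@H]3c4ccc(OCc5ccccc5)c(Br)c4O[C@H](c4ccc(OCc5ccccc5)c(OCc5ccccc5)c4)[C@H]3O)c1OCc5ccccc5)O[C@H](c1ccc(OCc5ccccc5)c(OCc5ccccc5)c1)[C@@H](OCc5ccccc5)C2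
A5 | alternative 2 | Claisen product: E-alkene with free ortho phenol in place of the pyran ring of unit D | C(c5ccccc5)Oc1ccc2c(c1)O[C@H](c1ccc(OCc5ccccc5)c(OCc5ccccc5)c1)[C@@H](OCc5ccccc5)[C@@H]2c1cc2c(cc1OCc5ccccc5)O[C@H](c1ccc(OCc5ccccc5)c(OCc5ccccc5)c1)[C@@H](OCc5ccccc5)[C@@H]2c1c(OCc5ccccc5)c2c(c([C@@H](/C=C/c4ccc(OCc5ccccc5)c(OCc5ccccc5)c4)c4ccc(OCc5ccccc5)c(Br)c4O)c1OCc5ccccc5)O[C@H](c1ccc(OCc5ccccc5)c(OCc5ccccc5)c1)[C@@H](OCc5ccccc5)C2
A6 | alternative 3 | protected tetraflavanoid with a pinacol boronate at C3 of unit B | C(c5ccccc5)Oc1ccc2c(c1)O[C@H](c1ccc(OCc5ccccc5)c(OCc5ccccc5)c1)[C@@H](OCc5ccccc5)[C@@H]2c1cc2c(cc1OCc5ccccc5)O[C@H](c1ccc(OCc5ccccc5)c(OCc5ccccc5)c1)[C@@H](B6OC(C)(C)C(C)(C)O6)[C@@H]2c1c(OCc5ccccc5)c2c(c([C@@H]3c4ccc(OCc5ccccc5)cc4O[C@H](c4ccc(OCc5ccccc5)c(OCc5ccccc5)c4)[C@H]3OCc5ccccc5)c1OCc5ccccc5)O[C@H](c1ccc(OCc5ccccc5)c(OCc5ccccc5)c1)[C@@H](OCc5ccccc5)C2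
A7 | alternative 3 | phenol component: unit A carrying a 2-(benzyloxy)-4-hydroxyphenyl group at C4 | C(c5ccccc5)Oc1ccc2c(c1)O[C@H](c1ccc(OCc5ccccc5)c(OCc5ccccc5)c1)[C@@H](OCc5ccccc5)[C@@H]2c1ccc(O)cc1OCc5ccccc5
A8 | alternative 3 | aldehyde component: perbenzylated C–D dimer with a formyl group at C6 of the catechin unit | O=Cc1c(OCc5ccccc5)c2c(c([C@@H]3c4ccc(OCc5ccccc5)cc4O[C@H](c4ccc(OCc5ccccc5)c(OCc5ccccc5)c4)[C@H]3OCc5ccccc5)c1OCc5ccccc5)O[C@H](c1ccc(OCc5ccccc5)c(OCc5ccccc5)c1)[C@@H](OCc5ccccc5)C2
A9 | alternative 3 | (E)-2-[3,4-bis(benzyloxy)styryl]-4,4,5,5-tetramethyl-1,3,2-dioxaborolane | CC1(C)OB(/C=C/c2ccc(OCc3ccccc3)c(OCc3ccccc3)c2)OC1(C)C
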